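## The problem

Target 24 is a β-hydroxydihydrochalcone. A three-carbon chain, C(=O)–CH2–CH(OH), joins C5 of a 6-hydroxy-2,3-dihydrobenzofuran (ring atoms O1, C2, C3, C3a, C4–C7, C7a) to C6 of a 2,2-dimethylchroman. There are two stereocentres, both S: C2 of the dihydrofuran, which carries a 2-hydroxypropan-2-yl group, and the benzylic carbinol of the chain. An arene, a carbonyl and a methylene lie between them, so neither can relay its configuration to the other. Each has to be set by a reagent on its own fragment, and the fragments then joined. The resorcinol-type ring needs regiocontrol: its two oxygens must be told apart (one becomes O1, the other the free C6 phenol), and the acyl group must enter at C5, ortho to the phenol and para to O1. The aldol unit is the fragile part. Its carbinol is benzylic to a para-alkoxy arene, so it ionises under acid and is lost through the enolate under base, in both cases towards the chalcone, which can close further onto the C6 hydroxyl to a flavanone; retro-aldol cleavage is a third hazard. Protecting groups therefore have to leave under neutral or buffered conditions, and the β-oxygen should stay masked until the end. The feature that the plan exploits is that C2 is an α-oxy methine bonded to C3, a benzylic CH2 on C3a, while O1 sits on the neighbouring C7a. Cutting C2–C3 leaves an ortho-alkoxybenzaldehyde derivative in which the formyl carbon is C3 and an O–CH2 group is C2, with a carbene at C3 five atoms from the C–H bond it must enter.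

## Retrosynthesis

**Unmasking, 24 from 23 from 22.** No skeletal bond is cut. The two aliphatic hydroxyls are carried as silyl ethers (tertiary TES, benzylic TBS) and the phenol as a benzyl ether. The benzyl group is chosen over an acetal-type phenol protection because it leaves by hydrogenolysis, so no acid meets the aldol unit. It is removed first (22 to 23) while the carbinol is still silylated and inert to hydrogenolysis. Buffered fluoride then frees both alcohols (23 to 24).

**Aryl–carbonyl bond C5–C(=O), 22 from 10 and 19.** This cut divides the molecule into two halves of similar size, each with one stereocentre: aryl bromide 10 and the β-silyloxy Weinreb amide 19. The neighbouring cut, Cα–Cβ by an aldol between an ortho-oxygenated acetophenone and a chroman aldehyde, would have to create the carbinol at the moment of coupling under catalyst control on a poor substrate class. A Friedel–Crafts acylation would need acid. The forward reaction is asked only for clean bromine–lithium exchange and single addition to the amide.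

**C5–Br, 10 from 9.** The bromine marks the acylation site. In 9 the position para to O1 and ortho to the benzyloxy group is the most activated and least hindered, so electrophilic bromination should find it unaided.

**C2–C3 (key cut), 9 from 6.** Cutting C2–C3 turns the bicyclic ether with its stereocentre into an achiral, open-chain aryl ether, tosylhydrazone 6. The neighbouring cuts were weighed. Cutting O1–C2 means phenol attack on an epoxide or activated diol; this needs a prenyl arene, an asymmetric oxidation and an inversion. Cutting C3–C3a means an aryl nucleophile on a chiral three-carbon unit, and the two resorcinol oxygens then arrive undifferentiated. The C2–C3 cut alone starts from an aldehyde whose formyl carbon is already C3 and whose two hydroxyls differ intrinsically. The forward reaction must generate a carbene at C3, insert it 1,5 into one O–CH2 hydrogen, and distinguish the two enantiotopic hydrogens.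

**Assembly of the carbene precursor, 6 from 5, 4, 2, 3 and 1.** Tosylhydrazone 6 comes from aldehyde 5 by condensation. The silyl ether in 5 comes from tertiary alcohol 4. Alcohol 4 arises by opening 2,2-dimethyloxirane 3 with the chelated 2-hydroxyl of 4-(benzyloxy)-2-hydroxybenzaldehyde 2, and 2 is the product of selective 4-O-benzylation of 2,4-dihydroxybenzaldehyde 1. The hydrogen bond between the 2-OH and the formyl group is what separates the two oxygens. All four steps are functional-group operations on one benzene ring.

**The chroman fragment, 19 from 18, 17, 16, 14, 15, 11 and 12.** Amide 19 is the silyl ether of hydroxy amide 18, made from hydroxy ester 17. The carbinol is set by asymmetric transfer hydrogenation of β-keto ester 16, a small, robust substrate for which aryl-ketone reduction is dependable. Ester 16 is the Claisen product of methyl ketone 14 with dimethyl carbonate 15. Ketone 14 is cut at the aryl–C4 and O–C2 bonds of the pyran ring to 4-hydroxyacetophenone 11 and isoprene 12.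

## Roads not taken

**Alternative 1:** The cut is C3–C3a together with both C–CH3 bonds of the side chain. In the forward key step the aryl Grignard reagent A3, under copper catalysis, opens methyl (R)-glycidate A2 at its CH2 terminus; a methyl organometallic added to the same flask converts the ester into the tertiary alcohol, giving diol A1.
- Merits: C2 comes from the chiral pool with certainty, three C–C bonds form in one flask, and every reaction type is familiar.
- Weak points: A1 is R at the carbinol where the target needs S, so the ring must be closed with inversion by activating the secondary hydroxyl after debenzylation. The adjacent tertiary hydroxyl can displace first to give an epoxide; reopening by the phenol then returns the opposite configuration at C2 or, by 6-endo attack, a chromanol. Configurational purity therefore rests on the relative rates of two intramolecular displacements.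
- Further weak points: attack of A3 on the ester competes with epoxide opening. The two identical benzyl ethers leave a free C6 phenol after cyclisation that must be protected again before the arene can be metalated.
- Comparison: in certainty of absolute configuration this road is better than the chosen plan, whose key step is unproven. The chosen plan sets against this a ring closure that gives the final configuration directly (no inversion, no epoxide leak), differentiation of the two oxygens by the inherent reactivity of 1, and a step count to bromide 10 that is no longer.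

**Alternative 2:** The cut is C3a–C4 and C5–C6, so the acylresorcinol ring is built de novo. The vinylogous silyl ketene acetal A6, a diene on a chiral 2,3-dihydrofuran, adds to ethynyl ketone A5, and elimination of the acetal methoxy group aromatises the adduct to A4. A4 is the same bis-silyl ether that the chosen route reaches as 23.
- Merits: the placing of acyl group and oxygens is dictated by the polarity of the two partners, so no bromination, metalation or phenol protection is needed. The convergence is as late as it can be, with only desilylation left.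
- Weak points: the C2 stereocentre must still be made, now in a non-aromatic heterocycle where the C2 hydrogen lies next to an electron-rich diene and the whole unit is hydrolytically fragile. A5 combines an acidic CH2, a β-silyloxy leaving group and a Michael acceptor, so elimination competes under thermal or Lewis-acidic cycloaddition conditions. Both partners need multi-step syntheses.
- Comparison: this road is superior in late-stage convergence and spares three steps after fragment union. The chosen plan sets against it robust aromatic intermediates throughout, a cheap pre-formed benzene ring, and a key step that itself creates C2.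

**Alternative 3:** The β-hydroxy ketone is traced to the trans-(2S,3R)-epoxy ketone A7 and that to (E)-chalcone A8. The forward key step is a catalytic asymmetric nucleophilic epoxidation of A8 with a hydroperoxide; a single-electron reductant then cleaves the Cα–O bond, and the R centre at Cβ becomes the S carbinol.
- Merits: fragment union is a simple Claisen–Schmidt condensation, asymmetric chalcone epoxidation is highly developed, and the chain is built in fewer steps than amide 19 requires.
- Weak points: the route leaves C2 untouched, so the dihydrofuran stereocentre must still come from elsewhere; it is an alternative for the carbinol, not for the ring. The para-alkoxyphenyl epoxide ionises easily. The last step removes an acetal from the phenol with acid while the β-hydroxy ketone is already free, which are the conditions for dehydration to the chalcone and flavanone closure.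
- Comparison: this road is shorter for the chain, and that is a real advantage. The chosen plan sets against it that the carbinol is fixed on a small β-keto ester before the fragments meet, that the aldol oxygen stays silylated until the final buffered step, and that no acid is used at the end.

Key step: step 5

Assumption: the sense of induction of Rh2(PTAD)4 with an aryl/hydrogen carbene is not established. The catalyst enantiomer is chosen to deliver the drawn configuration at C2.

## Route

Step 1
Reactants: 1 2,4-dihydroxybenzaldehyde
Product: 2 4-(benzyloxy)-2-hydroxybenzaldehyde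
Conditions: BnBr, NaHCO3, MeCN, 80 °C
Reagents that add atoms: benzyl bromide, BrCc1ccccc1
Why: The 2-OH is locked in a hydrogen bond to the formyl group and is the less nucleophilic hydroxyl, so a weak base ionises and benzylates only the 4-OH (regioselective Williamson etherification).

Step 2
Reactants: 2 4-(benzyloxy)-2-hydroxybenzaldehyde; 3 2,2-dimethyloxirane
Product: 4 4-(benzyloxy)-2-(2-hydroxy-2-methylpropoxy)benzaldehyde
Conditions: K2CO3 (0.5 equiv), DMF, 100 °C, sealed tube
Reagents that add atoms: none
Why: The phenoxide opens the epoxide at its unhindered CH2 terminus (base-mediated SN2 epoxide opening) to give the tertiary alcohol; the aldehyde has no α-hydrogen and tolerates carbonate.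

Step 3
Reactants: 4 4-(benzyloxy)-2-(2-hydroxy-2-methylpropoxy)benzaldehyde
Product: 5 4-(benzyloxy)-2-[2-methyl-2-(triethylsilyloxy)propoxy]benzaldehyde
Conditions: TESOTf, 2,6-lutidine, CH2Cl2, −78 to 0 °C
Reagents that add atoms: triethylsilyl trifluoromethanesulfonate, CC[Si](CC)(CC)OS(=O)(=O)C(F)(F)F
Why: A silyl triflate with a hindered pyridine base is the standard silylation of a tertiary alcohol; capping the hydroxyl removes the O–H insertion pathway of step 5.

Step 4
Reactants: 5 4-(benzyloxy)-2-[2-methyl-2-(triethylsilyloxy)propoxy]benzaldehyde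
Product: 6 (E)-N'-{4-(benzyloxy)-2-[2-methyl-2-(triethylsilyloxy)propoxy]benzylidene}-4-methylbenzenesulfonohydrazide
Conditions: TsNHNH2, MeOH, rt
Reagents that add atoms: 4-methylbenzenesulfonohydrazide, Cc1ccc(cc1)S(=O)(=O)NN
Why: Condensation of an aryl aldehyde with a sulfonyl hydrazide (tosylhydrazone formation) gives the E isomer under essentially neutral conditions that spare the hindered silyl ether and the benzyl ether.

Step 5
Reactants: 6 (E)-N'-{4-(benzyloxy)-2-[2-methyl-2-(triethylsilyloxy)propoxy]benzylidene}-4-methylbenzenesulfonohydrazide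
Product: 9 (S)-6-(benzyloxy)-2-[2-(triethylsilyloxy)propan-2-yl]-2,3-dihydrobenzofuran, via tosylhydrazone sodium salt 7 (not isolated), via aryldiazomethane 8 (not isolated)
Conditions: NaH, THF, 0 °C; then Rh2(PTAD)4 [dirhodium tetrakis((1-adamantyl)(phthalimido)acetate)] (1 mol %, in the enantiomer that leads to the 2S product), BnEt3NCl (10 mol %), 1,4-dioxane, 40 °C, high dilution
Reagents that add atoms: none
Why: Proposed new method: sodium salt 7 fragments on gentle warming under phase transfer (Bamford–Stevens) to aryldiazomethane 8, which the dirhodium tetracarboxylate consumes as it forms; loss of N2 gives an electrophilic rhodium carbene at the future C3, and this enters one O–CH2 hydrogen through a concerted, hydride-transfer-like three-centre transition state, forming C2–C3. The closest known reaction type is the enantioselective 1,5 C–H insertion of donor/donor (diaryl or aryl/alkyl) dirhodium carbenes into ether C–H bonds to give 2,3-dihydrobenzofurans, together with racemic metal-catalysed cyclisations of tosylhydrazone-derived ortho-alkoxyaryl carbenes; an aryl/hydrogen carbene entering a CH2 next to a fully substituted carbon with asymmetric induction is not on record. The dihydrofuran ring closes by 1,5-insertion, the carbene carbon and the O–CH2 carbon being tied through C3a, C7a and O1 so that only the five-membered ring is within reach. C2 is the only new stereocentre and is set by the chiral carboxylate pocket of the catalyst, which must choose between the two enantiotopic hydrogens of a prochiral methylene; no substrate stereocentre helps or hinders. Site selectivity is secured by the substrate: the O–CH2 hydrogens are the only C–H bonds activated by an oxygen lone pair and held 1,5 to the carbene, the benzyl ether sits para and cannot reach, the methyl and ethyl C–H bonds would need transition states of seven or more members, and the tertiary hydroxyl is silylated so that O–H insertion is excluded. Chemoselectivity against azine and stilbene formation is sought through slow release of 8 at about 40 °C and high dilution. The electron-rich 2,4-dialkoxyaryl group stabilises the carbene and should lengthen its lifetime enough for the hindered insertion.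

Step 6
Reactants: 9 (S)-6-(benzyloxy)-2-[2-(triethylsilyloxy)propan-2-yl]-2,3-dihydrobenzofuran
Product: 10 (S)-6-(benzyloxy)-5-bromo-2-[2-(triethylsilyloxy)propan-2-yl]-2,3-dihydrobenzofuran
Conditions: NBS, MeCN, 0 °C, dark
Reagents that add atoms: N-bromosuccinimide, O=C1CCC(=O)N1Br
Why: Electrophilic aromatic bromination; C5 is para to O1 and ortho to the benzyloxy group, whereas C7 is crowded between two oxygens and C4 is meta to both, so C5 should react alone; the stereocentre is not involved.

Step 7
Reactants: 11 4-hydroxyacetophenone; 12 isoprene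
Product: 14 1-(2,2-dimethylchroman-6-yl)ethan-1-one, via ortho-prenylphenol 13 (not isolated)
Conditions: 85% H3PO4, xylene, 35 °C
Reagents that add atoms: none
Why: Acid-mediated Friedel–Crafts prenylation ortho to the hydroxyl (the para position is blocked by the acetyl group) followed by Markovnikov hydroalkoxylation of the prenyl double bond closes the 2,2-dimethylchroman (phenol–isoprene chroman annulation).

Step 8
Reactants: 14 1-(2,2-dimethylchroman-6-yl)ethan-1-one; 15 dimethyl carbonate
Product: 16 methyl 3-(2,2-dimethylchroman-6-yl)-3-oxopropanoate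
Conditions: NaH, THF, reflux; then aq. HCl
Reagents that add atoms: none
Why: Crossed Claisen condensation of the methyl ketone enolate with a carbonate; deprotonation of the β-keto ester product drives it to completion.

Step 9
Reactants: 16 methyl 3-(2,2-dimethylchroman-6-yl)-3-oxopropanoate
Product: 17 methyl (S)-3-(2,2-dimethylchroman-6-yl)-3-hydroxypropanoate
Conditions: RuCl[(S,S)-TsDPEN](p-cymene) (1 mol %), HCO2H/Et3N (5:2), 40 °C
Reagents that add atoms: none
Why: Noyori-type asymmetric transfer hydrogenation of an aryl ketone; the (S,S)-configured ruthenium hydride delivers hydride to the face that gives (S)-1-arylalkanols, and the ester-bearing CH2 ranks below the aryl group just as CH3 does in acetophenone, so the carbinol should be S.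

Step 10
Reactants: 17 methyl (S)-3-(2,2-dimethylchroman-6-yl)-3-hydroxypropanoate
Product: 18 (S)-3-(2,2-dimethylchroman-6-yl)-3-hydroxy-N-methoxy-N-methylpropanamide
Conditions: MeNH(OMe)·HCl, iPrMgCl, THF, −20 to 0 °C
Reagents that add atoms: N,O-dimethylhydroxylamine hydrochloride, CNOC.Cl
Why: Weinreb amidation of an ester by the chloromagnesium amide; the β-hydroxyl is carried as its magnesium alkoxide, and the stereocentre, not being α to the carbonyl, is untouched.

Step 11
Reactants: 18 (S)-3-(2,2-dimethylchroman-6-yl)-3-hydroxy-N-methoxy-N-methylpropanamide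
Product: 19 (S)-3-(tert-butyldimethylsilyloxy)-3-(2,2-dimethylchroman-6-yl)-N-methoxy-N-methylpropanamide
Conditions: TBSCl, imidazole, DMF, rt
Reagents that add atoms: tert-butyldimethylsilyl chloride, CC(C)(C)[Si](C)(C)Cl
Why: Standard silylation of a secondary alcohol; the TBS ether prevents alkoxide chemistry in step 12 and keeps the aldol oxygen masked through the hydrogenolysis.

Step 12
Reactants: 10 (S)-6-(benzyloxy)-5-bromo-2-[2-(triethylsilyloxy)propan-2-yl]-2,3-dihydrobenzofuran; 19 (S)-3-(tert-butyldimethylsilyloxy)-3-(2,2-dimethylchroman-6-yl)-N-methoxy-N-methylpropanamide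
Product: 22 (S)-1-[(S)-6-(benzyloxy)-2-[2-(triethylsilyloxy)propan-2-yl]-2,3-dihydrobenzofuran-5-yl]-3-(tert-butyldimethylsilyloxy)-3-(2,2-dimethylchroman-6-yl)propan-1-one, via aryllithium 20 (not isolated), via tetrahedral lithium adduct 21 (not isolated)
Conditions: n-BuLi, THF, −78 °C; then 19, −78 to −30 °C; aq. NH4Cl
Reagents that add atoms: none
Why: Bromine–lithium exchange outruns deprotonation at −78 °C, and the aryllithium adds only once because chelated adduct 21 persists until the quench (Weinreb ketone synthesis); both stereocentres are remote from the reacting atoms.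

Step 13
Reactants: 22 (S)-1-[(S)-6-(benzyloxy)-2-[2-(triethylsilyloxy)propan-2-yl]-2,3-dihydrobenzofuran-5-yl]-3-(tert-butyldimethylsilyloxy)-3-(2,2-dimethylchroman-6-yl)propan-1-one
Product: 23 (S)-3-(tert-butyldimethylsilyloxy)-3-(2,2-dimethylchroman-6-yl)-1-[(S)-6-hydroxy-2-[2-(triethylsilyloxy)propan-2-yl]-2,3-dihydrobenzofuran-5-yl]propan-1-one
Conditions: H2 (1 atm), Pd/C (palladium on carbon), EtOAc, rt
Reagents that add atoms: none
Why: Hydrogenolysis of an aryl benzyl ether is fast and neutral; the bulky benzylic silyl ether and the aryl ketone react far more slowly in EtOAc, and the freed phenol is held in a hydrogen bond to the ketone.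

Step 14
Reactants: 23 (S)-3-(tert-butyldimethylsilyloxy)-3-(2,2-dimethylchroman-6-yl)-1-[(S)-6-hydroxy-2-[2-(triethylsilyloxy)propan-2-yl]-2,3-dihydrobenzofuran-5-yl]propan-1-one
Product: 24 (S)-3-(2,2-dimethylchroman-6-yl)-3-hydroxy-1-[(S)-6-hydroxy-2-(2-hydroxypropan-2-yl)-2,3-dihydrobenzofuran-5-yl]propan-1-one
Conditions: HF·pyridine, pyridine, THF, 0 °C to rt
Reagents that add atoms: none
Why: Fluoride cleavage of both silyl ethers in a pyridine-buffered medium stays close to neutral, so neither enolate-driven loss of the β-oxygen nor ionisation of the para-alkoxybenzylic carbinol is promoted; no stereocentre is touched.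

## Compound list

1 | 2,4-dihydroxybenzaldehyde | O=Cc1ccc(O)cc1O | starting material
2 | 4-(benzyloxy)-2-hydroxybenzaldehyde | O=Cc1ccc(OCc2ccccc2)cc1O | intermediate
3 | 2,2-dimethyloxirane | CC1(C)CO1 | starting material
4 | 4-(benzyloxy)-2-(2-hydroxy-2-methylpropoxy)benzaldehyde | O=Cc1ccc(OCc2ccccc2)cc1OCC(C)(C)O | intermediate
5 | 4-(benzyloxy)-2-[2-methyl-2-(triethylsilyloxy)propoxy]benzaldehyde | O=Cc1ccc(OCc2ccccc2)cc1OCC(C)(C)O[Si](CC)(CC)CC | intermediate
6 | (E)-N'-{4-(benzyloxy)-2-[2-methyl-2-(triethylsilyloxy)propoxy]benzylidene}-4-methylbenzenesulfonohydrazide | Cc1ccc(cc1)S(=O)(=O)N/N=C/c1ccc(OCc2ccccc2)cc1OCC(C)(C)O[Si](CC)(CC)CC | intermediate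
7 | sodium salt of tosylhydrazone 6 | Cc1ccc(cc1)S(=O)(=O)[N-]/N=C/c1ccc(OCc2ccccc2)cc1OCC(C)(C)O[Si](CC)(CC)CC.[Na+] | intermediate
8 | 4-(benzyloxy)-1-(diazomethyl)-2-[2-methyl-2-(triethylsilyloxy)propoxy]benzene | [N-]=[N+]=Cc1ccc(OCc2ccccc2)cc1OCC(C)(C)O[Si](CC)(CC)CC | intermediate
9 | (S)-6-(benzyloxy)-2-[2-(triethylsilyloxy)propan-2-yl]-2,3-dihydrobenzofuran | CC[Si](CC)(CC)OC(C)(C)[C@@H]1Cc2ccc(OCc3ccccc3)cc2O1 | intermediate
10 | (S)-6-(benzyloxy)-5-bromo-2-[2-(triethylsilyloxy)propan-2-yl]-2,3-dihydrobenzofuran | CC[Si](CC)(CC)OC(C)(C)[C@@H]1Cc2cc(Br)c(OCc3ccccc3)cc2O1 | intermediate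
11 | 4-hydroxyacetophenone | CC(=O)c1ccc(O)cc1 | starting material
12 | isoprene | C=CC(C)=C | starting material
13 | 1-[4-hydroxy-3-(3-methylbut-2-en-1-yl)phenyl]ethan-1-one | CC(=O)c1ccc(O)c(CC=C(C)C)c1 | intermediate
14 | 1-(2,2-dimethylchroman-6-yl)ethan-1-one | CC(=O)c1ccc2OC(C)(C)CCc2c1 | intermediate
15 | dimethyl carbonate | COC(=O)OC | starting material
16 | methyl 3-(2,2-dimethylchroman-6-yl)-3-oxopropanoate | COC(=O)CC(=O)c1ccc2OC(C)(C)CCc2c1 | intermediate
17 | methyl (S)-3-(2,2-dimethylchroman-6-yl)-3-hydroxypropanoate | CC1(C)CCc2cc([C@@H](O)CC(=O)OC)ccc2O1 | intermediate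
18 | (S)-3-(2,2-dimethylchroman-6-yl)-3-hydroxy-N-methoxy-N-methylpropanamide | CC1(C)CCc2cc([C@@H](O)CC(=O)N(C)OC)ccc2O1 | intermediate
19 | (S)-3-(tert-butyldimethylsilyloxy)-3-(2,2-dimethylchroman-6-yl)-N-methoxy-N-methylpropanamide | CC1(C)CCc2cc([C@@H](O[Si](C)(C)C(C)(C)C)CC(=O)N(C)OC)ccc2O1 | intermediate
20 | {(S)-6-(benzyloxy)-2-[2-(triethylsilyloxy)propan-2-yl]-2,3-dihydrobenzofuran-5-yl}lithium | CC[Si](CC)(CC)OC(C)(C)[C@@H]1Cc2cc([Li])c(OCc3ccccc3)cc2O1 | intermediate
21 | lithium alkoxide adduct of 20 and 19 (tetrahedral N-methoxy-N-methyl hemiaminal, new carbon undefined) | CC1(C)CCc2cc([C@@H](O[Si](C)(C)C(C)(C)C)CC(O[Li])(N(C)OC)c3cc4c(cc3OCc5ccccc5)O[C@H](C(C)(C)O[Si](CC)(CC)CC)C4)ccc2O1 | intermediate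
22 | (S)-1-[(S)-6-(benzyloxy)-2-[2-(triethylsilyloxy)propan-2-yl]-2,3-dihydrobenzofuran-5-yl]-3-(tert-butyldimethylsilyloxy)-3-(2,2-dimethylchroman-6-yl)propan-1-one | CC1(C)CCc2cc([C@@H](O[Si](C)(C)C(C)(C)C)CC(=O)c3cc4c(cc3OCc5ccccc5)O[C@H](C(C)(C)O[Si](CC)(CC)CC)C4)ccc2O1 | intermediate
23 | (S)-3-(tert-butyldimethylsilyloxy)-3-(2,2-dimethylchroman-6-yl)-1-[(S)-6-hydroxy-2-[2-(triethylsilyloxy)propan-2-yl]-2,3-dihydrobenzofuran-5-yl]propan-1-one | CC1(C)CCc2cc([C@@H](O[Si](C)(C)C(C)(C)C)CC(=O)c3cc4c(cc3O)O[C@H](C(C)(C)O[Si](CC)(CC)CC)C4)ccc2O1 | intermediate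
24 | (S)-3-(2,2-dimethylchroman-6-yl)-3-hydroxy-1-[(S)-6-hydroxy-2-(2-hydroxypropan-2-yl)-2,3-dihydrobenzofuran-5-yl]propan-1-one | CC1(C)CCc2cc([C@@H](O)CC(=O)c3cc4c(cc3O)O[C@H](C(C)(C)O)C4)ccc2O1 | target

## Step count and risks

Total step count: 14. Longest linear sequence: 9 steps (steps 1 to 6, then 12 to 14); the chroman branch (steps 7 to 11) is 5 steps before the union.

**Step 5 (key step, proposed new method).**
- What may go wrong: bimolecular consumption of the diazo compound (azine and stilbene formation) may outpace insertion, because the O–CH2 group is neopentyl-like and inductively deactivated by the β-silyloxy group. The catalyst may also discriminate poorly between the enantiotopic hydrogens of a carbene whose second substituent is only hydrogen.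
- Fallback (known chemistry): from 2, O-alkylation with ethyl bromoacetate (K2CO3, DMF) gives ethyl 2-[5-(benzyloxy)-2-formylphenoxy]acetate F1. On heating in the same flask F1 undergoes intramolecular aldol condensation (Rap–Stoermer-type benzofuran synthesis, again forming C2–C3) to ethyl 6-(benzyloxy)benzofuran-2-carboxylate F2.
- Excess MeMgBr converts the ester into 2-[6-(benzyloxy)benzofuran-2-yl]propan-2-ol F3.
- Asymmetric hydrogenation of the furan C2=C3 bond follows, with Ru(cod)(2-methylallyl)2 and a chiral N-heterocyclic carbene ligand, a catalyst type established for 2-substituted benzofurans and inert towards benzyl ethers. The ligand antipode is chosen for the 2S product, (S)-2-[6-(benzyloxy)-2,3-dihydrobenzofuran-2-yl]propan-2-ol F4.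
- Silylation with TESOTf and 2,6-lutidine returns the route at 9.

**Step 7.**
- What may go wrong: sluggish ring C-alkylation of a phenol deactivated by the acetyl group, with competing O-prenylation, double alkylation and oligomerisation of the diene.
- Fallback: from 11, O-alkylation with 3-chloro-3-methylbut-1-yne (K2CO3, KI, acetone, reflux) gives 1-[4-(2-methylbut-3-yn-2-yloxy)phenyl]ethan-1-one F5.
- Heating in N,N-diethylaniline triggers the aromatic propargyl Claisen rearrangement, hydrogen shift and 6π-electrocyclisation to 1-(2,2-dimethyl-2H-chromen-6-yl)ethan-1-one F6.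
- Hydrogenation of the chromene double bond (H2, Pd/C, EtOAc) returns the route at 14.

**Step 12.**
- What may go wrong: proton transfer from the α-CH2 of 19 to the hindered aryllithium (enolisation followed by β-elimination of silanolate) may compete with addition to the amide carbonyl, returning debrominated arene.
- Fallback: from 19, reduction with iBu2AlH at −78 °C gives (S)-3-(tert-butyldimethylsilyloxy)-3-(2,2-dimethylchroman-6-yl)propanal F7, a much better electrophile.
- Addition of aryllithium 20 (from 10) gives (3S)-1-[(S)-6-(benzyloxy)-2-[2-(triethylsilyloxy)propan-2-yl]-2,3-dihydrobenzofuran-5-yl]-3-(tert-butyldimethylsilyloxy)-3-(2,2-dimethylchroman-6-yl)propan-1-ol F8 as a mixture of epimers at the new carbinol.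
- Dess–Martin oxidation removes that centre and returns the route at 22.

**Step 14.**
- What may go wrong: loss of the aldol oxygen, by enolate-driven β-elimination or by ionisation at the para-alkoxybenzylic carbon, leading on to the chalcone and its flavanone. This is most likely during the long exposure that the more hindered silyl ether may need.
- Fallback: carry both aliphatic oxygens as triethylsilyl ethers so that the final cleavage can be run colder and shorter. From 18, silylation with chlorotriethylsilane and imidazole gives (S)-3-(2,2-dimethylchroman-6-yl)-N-methoxy-N-methyl-3-(triethylsilyloxy)propanamide F9.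
- Addition of aryllithium 20 proceeds through the tetrahedral lithium adduct of 20 and F9 F10 to (S)-1-[(S)-6-(benzyloxy)-2-[2-(triethylsilyloxy)propan-2-yl]-2,3-dihydrobenzofuran-5-yl]-3-(2,2-dimethylchroman-6-yl)-3-(triethylsilyloxy)propan-1-one F11.
- Hydrogenolysis (H2, Pd/C, EtOAc) gives (S)-3-(2,2-dimethylchroman-6-yl)-1-[(S)-6-hydroxy-2-[2-(triethylsilyloxy)propan-2-yl]-2,3-dihydrobenzofuran-5-yl]-3-(triethylsilyloxy)propan-1-one F12.
- Brief treatment with pyridine-buffered HF·pyridine at 0 °C returns the route at 24.

## Further compounds

F1 | step 5 | ethyl 2-[5-(benzyloxy)-2-formylphenoxy]acetate | CCOC(=O)COc1cc(OCc2ccccc2)ccc1C=O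
F2 | step 5 | ethyl 6-(benzyloxy)benzofuran-2-carboxylate | CCOC(=O)c1cc2ccc(OCc3ccccc3)cc2o1
F3 | step 5 | 2-[6-(benzyloxy)benzofuran-2-yl]propan-2-ol | CC(C)(O)c1cc2ccc(OCc3ccccc3)cc2o1
F4 | step 5 | (S)-2-[6-(benzyloxy)-2,3-dihydrobenzofuran-2-yl]propan-2-ol | CC(C)(O)[C@@H]1Cc2ccc(OCc3ccccc3)cc2O1
F5 | step 7 | 1-[4-(2-methylbut-3-yn-2-yloxy)phenyl]ethan-1-one | CC(=O)c1ccc(OC(C)(C)C#C)cc1
F6 | step 7 | 1-(2,2-dimethyl-2H-chromen-6-yl)ethan-1-one | CC(=O)c1ccc2OC(C)(C)C=Cc2c1
F7 | step 12 | (S)-3-(tert-butyldimethylsilyloxy)-3-(2,2-dimethylchroman-6-yl)propanal | CC1(C)CCc2cc([C@@H](O[Si](C)(C)C(C)(C)C)CC=O)ccc2O1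
F8 | step 12 | (3S)-1-[(S)-6-(benzyloxy)-2-[2-(triethylsilyloxy)propan-2-yl]-2,3-dihydrobenzofuran-5-yl]-3-(tert-butyldimethylsilyloxy)-3-(2,2-dimethylchroman-6-yl)propan-1-ol (epimers at C1) | CC1(C)CCc2cc([C@@H](O[Si](C)(C)C(C)(C)C)CC(O)c3cc4c(cc3OCc5ccccc5)O[C@H](C(C)(C)O[Si](CC)(CC)CC)C4)ccc2O1
F9 | step 14 | (S)-3-(2,2-dimethylchroman-6-yl)-N-methoxy-N-methyl-3-(triethylsilyloxy)propanamide | CC1(C)CCc2cc([C@@H](O[Si](CC)(CC)CC)CC(=O)N(C)OC)ccc2O1
F10 | step 14 | tetrahedral lithium adduct of 20 and F9 | CC1(C)CCc2cc([C@@H](O[Si](CC)(CC)CC)CC(O[Li])(N(C)OC)c3cc4c(cc3OCc5ccccc5)O[C@H](C(C)(C)O[Si](CC)(CC)CC)C4)ccc2O1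
F11 | step 14 | (S)-1-[(S)-6-(benzyloxy)-2-[2-(triethylsilyloxy)propan-2-yl]-2,3-dihydrobenzofuran-5-yl]-3-(2,2-dimethylchroman-6-yl)-3-(triethylsilyloxy)propan-1-one | CC1(C)CCc2cc([C@@H](O[Si](CC)(CC)CC)CC(=O)c3cc4c(cc3OCc5ccccc5)O[C@H](C(C)(C)O[Si](CC)(CC)CC)C4)ccc2O1
F12 | step 14 | (S)-3-(2,2-dimethylchroman-6-yl)-1-[(S)-6-hydroxy-2-[2-(triethylsilyloxy)propan-2-yl]-2,3-dihydrobenzofuran-5-yl]-3-(triethylsilyloxy)propan-1-one | CC1(C)CCc2cc([C@@H](O[Si](CC)(CC)CC)CC(=O)c3cc4c(cc3O)O[C@H](C(C)(C)O[Si](CC)(CC)CC)C4)ccc2O1
A1 | alternative 1 | (R)-1-[2,4-bis(benzyloxy)phenyl]-3-methylbutane-2,3-diol | CC(C)(O)[C@H](O)Cc1ccc(OCc2ccccc2)cc1OCc1ccccc1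
A2 | alternative 1 | methyl (R)-glycidate | COC(=O)[C@H]1CO1
A3 | alternative 1 | 2,4-bis(benzyloxy)phenylmagnesium bromide | Br[Mg]c1ccc(OCc2ccccc2)cc1OCc1ccccc1
A4 | alternative 2 | (S)-3-(tert-butyldimethylsilyloxy)-3-(2,2-dimethylchroman-6-yl)-1-[(S)-6-hydroxy-2-[2-(triethylsilyloxy)propan-2-yl]-2,3-dihydrobenzofuran-5-yl]propan-1-one | CC1(C)CCc2cc([C@@H](O[Si](C)(C)C(C)(C)C)CC(=O)c3cc4c(cc3O)O[C@H](C(C)(C)O[Si](CC)(CC)CC)C4)ccc2O1
A5 | alternative 2 | (S)-5-(tert-butyldimethylsilyloxy)-5-(2,2-dimethylchroman-6-yl)pent-1-yn-3-one | CC1(C)CCc2cc([C@@H](O[Si](C)(C)C(C)(C)C)CC(=O)C#C)ccc2O1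
A6 | alternative 2 | (S)-5-[2-methoxy-2-(trimethylsilyloxy)ethenyl]-2-[2-(triethylsilyloxy)propan-2-yl]-2,3-dihydrofuran | COC(O[Si](C)(C)C)=CC1=CC[C@@H](C(C)(C)O[Si](CC)(CC)CC)O1
A7 | alternative 3 | [(2S,3R)-3-(2,2-dimethylchroman-6-yl)oxiran-2-yl][(S)-2-(2-hydroxypropan-2-yl)-6-(methoxymethoxy)-2,3-dihydrobenzofuran-5-yl]methanone | CC1(C)CCc2cc([C@H]3O[C@@H]3C(=O)c3cc4c(cc3OCOC)O[C@H](C(C)(C)O)C4)ccc2O1
A8 | alternative 3 | (E)-3-(2,2-dimethylchroman-6-yl)-1-[(S)-2-(2-hydroxypropan-2-yl)-6-(methoxymethoxy)-2,3-dihydrobenzofuran-5-yl]prop-2-en-1-one | CC1(C)CCc2cc(/C=C/C(=O)c3cc4c(cc3OCOC)O[C@H](C(C)(C)O)C4)ccc2O1
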